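Early times speak against the hunch that a larger partner charge moves the target: the first readings climb at nearly one pace on both earlier runs.

the same everywhere: substrate 0.20 M
- Friday's: partner 0.17 M; run made earlier
- Monday's: partner 0.51 M; run made earlier
- oak: partner 0.200 M; time 15 min
- elm: partner 0.300 M; time 15 min
- larch: partner 0.500 M; time 15 min
- birch: partner 0.800 M; time 15 min
- cedar: partner 1.20 M; time 15 min

| Friday's: time / min | Friday's: target / % | Monday's: time / min | Monday's: target / % |
|---|---|---|---|
| 3.00 | 76 | 1.33 | 50 |
| 6.00 | 93 | 4.00 | 84 |
| 10.0 | 91 | 8.00 | 91 |
| 12.0 | 93 | 10.0 | 92 |
| 15.0 | 94 | 15.0 | 92 |

(standard deviation of a reading: 1.5 percentage points)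

- amount of target at the end, in percent of the substrate charged for oak, elm, larch, birch, cedar, in this order
- how the row runs (falls all the way / rises, then falls / hardly changes / rises all the way / falls, then rises)

- steps thought possible: substrate -> target; substrate <-> intermediate A; partner + intermediate A <-> intermediate B; intermediate A -> side product; partner + intermediate B <-> intermediate C; intermediate C <-> intermediate D
- "hardly changes" means that all values lie within two and a half points (for a concentration: within two and a half percent of the largest)

1. The flat readings of both runs average 92.3%. Against that plateau, Friday's reading at 3.00 min gives a rate constant of 0.578 min⁻¹. Monday's at 4.00 min gives 0.603 min⁻¹, with [partner] 3.00 times higher.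

2. The substrate lifetime, taken from Friday's reading, is therefore about 1.73 min, far shorter than the 15 min of the row, so the row should read plateaus.

3. Friday's partner charge was 85.0% of the substrate charge, less than the plateau, so the target does not take partner mole for mole.

4. The plateau is the large term, and the correction is the missing 7.71%. The selectivity factor, plateau over missing share, reads 12.0. Friday's and Monday's plateaus differ by 1.1 percentage points, against a scatter of 1.5 points per reading, so the factor shows no visible partner dependence.

5. The reckoning commits to 92.3% from oak to cedar, a row that hardly changes, although birch and cedar stand above Monday's charge.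

The forecast gave 93% for oak, a little above this reckoning, and 92% from elm to cedar, a row that hardly changes, holding that “tripling the partner leaves the rate unchanged”.

The flasks give 93.8%, 93.8%, 93.8%, 93.7% and 93.6%: the row hardly changes, with oak 1.5 points above the reckoned plateau.

    substrate → target (k = 0.530 min⁻¹)
    substrate ⇌ intermediate A (K = 3.00, k = 0.0380 min⁻¹)
    partner + intermediate A ⇌ intermediate B (K = 0.750 L mol⁻¹, k = 1.40 L mol⁻¹ min⁻¹)
    intermediate A → side product (k = 0.0640 min⁻¹)
    partner + intermediate B ⇌ intermediate C (K = 3.20 L mol⁻¹, k = 0.0540 L mol⁻¹ min⁻¹)
    intermediate C ⇌ intermediate D (K = 4.50, k = 0.00620 min⁻¹)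

The selectivity factor of oak is 15.1, and that of cedar is 14.6, almost equal at [partner] 6.00 times apart. The missing share of cedar is owed to the conversion of substrate into intermediate A, a branch taken before partner enters. In cedar, the run without that step lifts the target from 93.6% to >99.9%, an effect of 6.3 points that covers 100% of what is missing.

(Readings and results stem from a simulated flask for substances that don't exist, noise included.)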